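The runs were computed with constants of no real substance.

The easy mistake was to expect more target from more coupling partner.

| flask | starting material | coupling partner | remark | time |
|---|---|---|---|---|
| ash | 0.90 M | 0.30 M | run made earlier |  |
| birch | 0.90 M | 2.6 M | run made earlier |  |
| alder | 0.51 M | 1.62 M | run made earlier |  |
| midnight | 0.25 M | 0.400 M |  | 15 min |
| autumn | 0.90 M | 0.400 M |  | 15 min |
| dusk | 0.90 M | 1.62 M |  | 15 min |
| spring | 0.25 M | 1.62 M |  | 15 min |
| summer | 0.90 M | 3.00 M |  | 15 min |
| noon | 0.25 M | 3.00 M |  | 15 min |

| run | time / min | target / % |
|---|---|---|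
| ash | 4.00 | 8 |
| ash | 8.00 | 20 |
| ash | 12.0 | 24 |
| ash | 15.0 | 24 |
| birch | 2.00 | 15 |
| birch | 5.00 | 37 |
| birch | 10.0 | 50 |
| birch | 15.0 | 50 |
| alder | 4.00 | 29 |
| alder | 8.00 | 52 |
| alder | 12.0 | 56 |
| alder | 15.0 | 58 |

(standard deviation of a reading: 1.5 percentage points)

* all flasks from highest to lowest amount of target, in percent of the starting material charged, at 15 min (midnight / autumn / dusk / spring / summer / noon)
* the amount of target, in percent of the starting material charged of the flask you put first, at 15 min
* the amount of target, in percent of the starting material charged of the flask you put last, at 15 min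

I assumed that the starting material was all taken up, that each used one coupling partner, and that whatever did not become target used a second. Birch, at its last reading of 50%, then kept c(coupling partner) = 1.25 M, and alder, at 58%, kept 0.896 M. I took the target share as c(even)/(c(even)+c). Birch read 1.25 M and alder 1.24 M. Their mean is c(even) = 1.24 M, the concentration of coupling partner at which target and loss split evenly.

The share sets what partner remains, and that sets the share, so I iterated. Dusk, started from a guess of 0.5, went 82.2%, 69.0%, 73.8%, 72.0%. Noon, with 3.00 M of coupling partner on 0.25 M of starting material, came to 32.5%. For noon to match dusk, c(even) would have to be 6.88 M, far above my reading. Midnight's ceiling was 89.6%. But ash read 20% at 8.00 min. I took that pace, in percent of starting material, as proportional to c(coupling partner), and my estimate for midnight in 15 min was 50.0%, less than the 72.0% of dusk. So I put dusk first. Scaling from ash, where coupling partner was the limiting reagent, gave autumn 32.0%, level with noon at the bottom.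

The forecast reasoned otherwise: “The plateau is therefore set by rate” and a lifetime. It gave noon > spring > summer > midnight > dusk > autumn, with 90% first and 26% last.

The flasks gave dusk > midnight > spring > summer > noon > autumn, with 63.9% first and 34.0% last.

    starting material + coupling partner ⇌ intermediate A (K = 23.0 M⁻¹, k = 0.00830 M⁻¹ s⁻¹)
    coupling partner + intermediate A → side product (k = 0.00130 M⁻¹ s⁻¹)
    intermediate A → target (k = 0.00280 s⁻¹)
    coupling partner + intermediate A → intermediate B (k = 3.30 × 10⁻⁴ M⁻¹ s⁻¹)
    intermediate B ⇌ intermediate C (K = 0.480, k = 0.0460 s⁻¹)
    intermediate C ⇌ intermediate D (K = 0.160, k = 3.90 × 10⁻⁴ s⁻¹)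

In dusk, half the turnover to intermediate A was done by 1.02 min, to side product by 3.56 min and to target by 4.66 min, while coupling partner fell to 30.0% of its charge. That remainder in c(even) gives 71.9%; dusk held 63.9% target at 15.0 min and 70.5% at 150 min.

For the dusk recipe with 0.54 M of starting material, c(even) gives 58.9%. That flask gave 59.1%.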